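**Strategy.** The ten-membered carbocycle is closed last, at the bond between the C3 carbinol and alkene carbon C4 (germacrane numbering), by an intramolecular Nozaki–Hiyama–Kishi addition of an (E)-alkenyl iodide to an aldehyde. This exploits the allylic alcohol C3(OH)–C4=C5 of ring C1–C10: one operation forms the ring, the C3 stereocentre and the target itself, since the acyclic precursor already carries the trans-fused methylene lactone (C7, C8, C11–C13) and both (R)-2-methylbutanoates. The precursor comes from an indium Barbier coupling of a C8-chiral bromomethyl butenolide with an iodo lactol whose ring fixes the C4=C5 geometry and releases the C6 and C15 hydroxyls.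

Key step: step 13

Assumption: atoms are named by germacrane numbering (ring C1–C10, C14 methyl on C10, C15 acyloxymethyl on C4, lactone C12 carbonyl closed to O–C8, C13 exocyclic methylene); compounds 1, 5, 10, 13 and 19 are taken as purchasable; the chiral ligand of step 13 is used in the antipode that directs Si-face addition to the C3 aldehyde, taken here to be the (S)-valinol-derived one.

Step 1
Reactants: 1 pent-3-yn-1-ol
Product: 2 tert-butyldimethyl(pent-3-yn-1-yloxy)silane
Conditions: TBSCl, imidazole, CH2Cl2, 0 °C to rt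
Reagents that add atoms: tert-butyldimethylsilyl chloride, CC(C)(C)[Si](C)(C)Cl
Why: Standard imidazole-promoted silylation of the primary alcohol gives a silyl ether that should survive the organometallic, metathesis and Barbier steps and is cleaved by fluoride late.

Step 2
Reactants: 2 tert-butyldimethyl(pent-3-yn-1-yloxy)silane
Product: 4 (E)-tert-butyl[(4-iodopent-3-en-1-yl)oxy]dimethylsilane, via alkenylzirconocene chloride 3 (not isolated)
Conditions: Cp2Zr(H)Cl (2 equiv), THF, 50 °C; then iodine, 0 °C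
Reagents that add atoms: iodine, I-I
Why: Hydrozirconation adds Zr–H syn across the alkyne and, with excess Cp2Zr(H)Cl and warming, equilibrates zirconium to the less hindered methyl-bearing carbon (3), so that iodinolysis with retention should give the E iodide that becomes the C1=C10 alkene with its C14 methyl.

Step 3
Reactants: 4 (E)-tert-butyl[(4-iodopent-3-en-1-yl)oxy]dimethylsilane; 5 (S)-epichlorohydrin
Product: 7 (2S,4E)-7-[(tert-butyldimethylsilyl)oxy]-1-chloro-4-methylhept-4-en-2-ol, via alkenyllithium 6 (not isolated)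
Conditions: t-BuLi (2.1 equiv), Et2O, −78 °C; then BF3·OEt2 and 5, −78 °C
Reagents that add atoms: none
Why: Iodine–lithium exchange proceeds with retention of alkene geometry and the alkenyllithium opens the BF3-activated epoxide at its unsubstituted carbon (epoxide ring opening), so the chiral-pool stereocentre, the future C8, is carried over untouched.

Step 4
Reactants: 7 (2S,4E)-7-[(tert-butyldimethylsilyl)oxy]-1-chloro-4-methylhept-4-en-2-ol
Product: 9 (3S,5E)-8-[(tert-butyldimethylsilyl)oxy]-5-methylocta-1,5-dien-3-ol, via epoxide 8 (not isolated)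
Conditions: trimethylsulfonium iodide (4 equiv), n-BuLi (3.9 equiv), THF, −10 °C to rt
Reagents that add atoms: trimethylsulfonium iodide, C[S+](C)C.[I-]
Why: Base closes the chlorohydrin to terminal epoxide 8 and excess dimethylsulfonium methylide (Corey–Chaykovsky reagent) opens it at CH2 and eliminates dimethyl sulfide, a known one-carbon homologation of epoxides to allylic alcohols that does not touch the carbinol stereocentre.

Step 5
Reactants: 9 (3S,5E)-8-[(tert-butyldimethylsilyl)oxy]-5-methylocta-1,5-dien-3-ol; 10 2-(bromomethyl)acrylic acid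
Product: 11 (3S,5E)-8-[(tert-butyldimethylsilyl)oxy]-5-methylocta-1,5-dien-3-yl 2-(bromomethyl)acrylate
Conditions: DCC, DMAP (5 mol%), CH2Cl2, 0 °C
Reagents that add atoms: none
Why: Steglich esterification with only catalytic DMAP at 0 °C acylates the secondary alcohol with retention while limiting attack on the allylic bromide.

Step 6
Reactants: 11 (3S,5E)-8-[(tert-butyldimethylsilyl)oxy]-5-methylocta-1,5-dien-3-yl 2-(bromomethyl)acrylate
Product: 12 (5S)-3-(bromomethyl)-5-[(2E)-5-((tert-butyldimethylsilyl)oxy)-2-methylpent-2-en-1-yl]furan-2(5H)-one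
Conditions: second-generation Grubbs catalyst (5 mol%), CH2Cl2, 40 °C, 5 mM
Reagents that add atoms: none
Why: Ring-closing metathesis of the acrylate and vinyl groups should form the five-membered butenolide and release ethene, the trisubstituted alkene being too hindered to take part.

Step 7
Reactants: 13 4-bromofuran-2(5H)-one
Product: 14 4-iodofuran-2(5H)-one
Conditions: NaI (3 equiv), acetone, 56 °C
Reagents that add atoms: sodium iodide, [Na+].[I-]
Why: Finkelstein-type halide exchange on the vinylogous acyl bromide runs by conjugate addition of iodide and loss of bromide and is driven by precipitation of NaBr.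

Step 8
Reactants: 14 4-iodofuran-2(5H)-one
Product: 15 4-iodo-2,5-dihydrofuran-2-ol
Conditions: iBu2AlH (1.1 equiv), CH2Cl2, −78 °C; aqueous potassium sodium tartrate; used crude
Reagents that add atoms: none
Why: At −78 °C iBu2AlH adds once to the lactone carbonyl and the aluminium hemiacetal survives until work-up (partial lactone reduction), giving a lactol whose ring holds the future C6 and C15 cis on the alkene with iodine trans to C6.

Step 9
Reactants: 12 (5S)-3-(bromomethyl)-5-[(2E)-5-((tert-butyldimethylsilyl)oxy)-2-methylpent-2-en-1-yl]furan-2(5H)-one; 15 4-iodo-2,5-dihydrofuran-2-ol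
Product: 18 (4S,5S)-5-[(2E)-5-((tert-butyldimethylsilyl)oxy)-2-methylpent-2-en-1-yl]-4-[(1S,2E)-1,4-dihydroxy-3-iodobut-2-en-1-yl]-3-methylideneoxolan-2-one, via open-chain hydroxy enal 16 (not isolated), via allylindium reagent 17 (not isolated)
Conditions: indium powder (1.5 equiv), THF/H2O 1:1, rt
Reagents that add atoms: none
Why: Barbier allylation in which allylindium reagent 17 adds through its γ-carbon (C7) to the open hydroxy-enal form 16 of the lactol in a six-membered chair (Zimmerman–Traxler) transition state, the aldehyde approaching the butenolide face opposite the C8 side chain (C7–H trans to C8–H) with its alkenyl group equatorial so that the C6 hydroxyl is set anti to C8 as the target requires, while opening of the lactol frees the C15 hydroxyl.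

Step 10
Reactants: 18 (4S,5S)-5-[(2E)-5-((tert-butyldimethylsilyl)oxy)-2-methylpent-2-en-1-yl]-4-[(1S,2E)-1,4-dihydroxy-3-iodobut-2-en-1-yl]-3-methylideneoxolan-2-one; 19 (R)-2-methylbutanoic acid
Product: 20 (1S,2E)-1-[(2S,3R)-2-[(2E)-5-((tert-butyldimethylsilyl)oxy)-2-methylpent-2-en-1-yl]-4-methylidene-5-oxooxolan-3-yl]-3-iodobut-2-ene-1,4-diyl bis[(2R)-2-methylbutanoate]
Conditions: 19 (3 equiv), DCC (3 equiv), DMAP (0.3 equiv), CH2Cl2, 0 °C to rt
Reagents that add atoms: none
Why: Double Steglich esterification should acylate the primary C15 and the secondary allylic C6 hydroxyl in one operation, the acid stereocentre coming from the chiral pool.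

Step 11
Reactants: 20 (1S,2E)-1-[(2S,3R)-2-[(2E)-5-((tert-butyldimethylsilyl)oxy)-2-methylpent-2-en-1-yl]-4-methylidene-5-oxooxolan-3-yl]-3-iodobut-2-ene-1,4-diyl bis[(2R)-2-methylbutanoate]
Product: 21 (1S,2E)-1-[(2S,3R)-2-[(2E)-5-hydroxy-2-methylpent-2-en-1-yl]-4-methylidene-5-oxooxolan-3-yl]-3-iodobut-2-ene-1,4-diyl bis[(2R)-2-methylbutanoate]
Conditions: HF·pyridine, pyridine/THF, 0 °C
Reagents that add atoms: none
Why: Fluoride-mediated desilylation with buffered HF·pyridine removes the primary silyl ether without touching the esters, the lactone or the alkenyl iodide.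

Step 12
Reactants: 21 (1S,2E)-1-[(2S,3R)-2-[(2E)-5-hydroxy-2-methylpent-2-en-1-yl]-4-methylidene-5-oxooxolan-3-yl]-3-iodobut-2-ene-1,4-diyl bis[(2R)-2-methylbutanoate]
Product: 22 (1S,2E)-3-iodo-1-[(2S,3R)-4-methylidene-2-[(2E)-2-methyl-5-oxopent-2-en-1-yl]-5-oxooxolan-3-yl]but-2-ene-1,4-diyl bis[(2R)-2-methylbutanoate]
Conditions: Dess–Martin periodinane, NaHCO3, CH2Cl2, 0 °C; used at once
Reagents that add atoms: none
Why: Dess–Martin oxidation under bicarbonate buffer should give the β,γ-unsaturated aldehyde without a base strong enough to move the C1=C10 alkene into conjugation.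

Step 13
Reactants: 22 (1S,2E)-3-iodo-1-[(2S,3R)-4-methylidene-2-[(2E)-2-methyl-5-oxopent-2-en-1-yl]-5-oxooxolan-3-yl]but-2-ene-1,4-diyl bis[(2R)-2-methylbutanoate]
Product: 24 (3R,6R,7R,8S)-3-hydroxy-6,15-bis[(2R)-2-methylbutanoyloxy]germacra-1(10)E,4E,11(13)-trien-12,8-olide, via alkenylchromium dichloride 23 (not isolated)
Conditions: CrCl2 (8 equiv), (S)-N-[2-(4-isopropyl-4,5-dihydrooxazol-2-yl)-6-methylphenyl]methanesulfonamide (8.8 equiv), Et3N (8.8 equiv), NiCl2 (0.5 equiv), THF, rt, slow addition of 22 to 2 mM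
Reagents that add atoms: none
Why: Nozaki–Hiyama–Kishi reaction in which zerovalent nickel, formed from NiCl2 and CrCl2, inserts into the C4–I bond with retention of alkene geometry and hands the alkenyl group to trivalent chromium (23), which adds to the C3 aldehyde. The closest known reaction type is the chromium/nickel-mediated macrocyclisation of alkenyl iodide–aldehydes to medium-ring allylic alcohols. The ten-membered ring closes in a 10-exo-trig mode, the C=O bond lying outside the forming ring. The only new stereocentre, C3 (R), arises from Si-face addition, which is to be controlled by the chiral sulfonamide ligand on chromium acting on the ring-closing conformation imposed by the trans lactone and the two E alkenes. The step needs chemoselectivity (alkenylchromium adds to aldehydes but not to the esters or the methylene lactone), retention of the E geometry fixed earlier by the lactol ring of 15, and ring closure over oligomerisation, which slow addition at high dilution should secure.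

**Compound list**

1 | pent-3-yn-1-ol | CC#CCCO | starting material
2 | tert-butyldimethyl(pent-3-yn-1-yloxy)silane | CC#CCCO[Si](C)(C)C(C)(C)C | intermediate
3 | chlorobis(cyclopentadienyl)[(E)-5-((tert-butyldimethylsilyl)oxy)pent-2-en-2-yl]zirconium (not isolated) | C/C(=C\CCO[Si](C)(C)C(C)(C)C)[Zr](Cl)(C1C=CC=C1)C1C=CC=C1 | intermediate
4 | (E)-tert-butyl[(4-iodopent-3-en-1-yl)oxy]dimethylsilane | C/C(I)=C\CCO[Si](C)(C)C(C)(C)C | intermediate
5 | (S)-epichlorohydrin, (S)-2-(chloromethyl)oxirane | ClC[C@@H]1CO1 | starting material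
6 | alkenyllithium from 4, lithium in place of iodine with geometry retained (not isolated) | C/C([Li])=C\CCO[Si](C)(C)C(C)(C)C | intermediate
7 | (2S,4E)-7-[(tert-butyldimethylsilyl)oxy]-1-chloro-4-methylhept-4-en-2-ol | ClC[C@@H](O)C/C(C)=C/CCO[Si](C)(C)C(C)(C)C | intermediate
8 | (S)-2-[(2E)-5-((tert-butyldimethylsilyl)oxy)-2-methylpent-2-en-1-yl]oxirane (not isolated) | O1C[C@@H]1C/C(C)=C/CCO[Si](C)(C)C(C)(C)C | intermediate
9 | (3S,5E)-8-[(tert-butyldimethylsilyl)oxy]-5-methylocta-1,5-dien-3-ol | C=C[C@@H](O)C/C(C)=C/CCO[Si](C)(C)C(C)(C)C | intermediate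
10 | 2-(bromomethyl)acrylic acid | C=C(CBr)C(=O)O | starting material
11 | (3S,5E)-8-[(tert-butyldimethylsilyl)oxy]-5-methylocta-1,5-dien-3-yl 2-(bromomethyl)acrylate | C=C(CBr)C(=O)O[C@H](C=C)C/C(C)=C/CCO[Si](C)(C)C(C)(C)C | intermediate
12 | (5S)-3-(bromomethyl)-5-[(2E)-5-((tert-butyldimethylsilyl)oxy)-2-methylpent-2-en-1-yl]furan-2(5H)-one | O=C1O[C@@H](C/C(C)=C/CCO[Si](C)(C)C(C)(C)C)C=C1CBr | intermediate
13 | 4-bromofuran-2(5H)-one | O=C1C=C(Br)CO1 | starting material
14 | 4-iodofuran-2(5H)-one | O=C1C=C(I)CO1 | intermediate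
15 | 4-iodo-2,5-dihydrofuran-2-ol (racemic at the hemiacetal carbon) | OC1C=C(I)CO1 | intermediate
16 | (2E)-4-hydroxy-3-iodobut-2-enal, open form of 15 with CHO and CH2OH cis (not isolated) | O=C/C=C(I)\CO | intermediate
17 | allylindium reagent from 12, drawn as the allylindium dibromide (not isolated) | Br[In](Br)CC1=C[C@H](C/C(C)=C/CCO[Si](C)(C)C(C)(C)C)OC1=O | intermediate
18 | (4S,5S)-5-[(2E)-5-((tert-butyldimethylsilyl)oxy)-2-methylpent-2-en-1-yl]-4-[(1S,2E)-1,4-dihydroxy-3-iodobut-2-en-1-yl]-3-methylideneoxolan-2-one | C=C1C(=O)O[C@@H](C/C(C)=C/CCO[Si](C)(C)C(C)(C)C)[C@@H]1[C@H](O)/C=C(I)\CO | intermediate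
19 | (R)-2-methylbutanoic acid | CC[C@@H](C)C(=O)O | starting material
20 | (1S,2E)-1-[(2S,3R)-2-[(2E)-5-((tert-butyldimethylsilyl)oxy)-2-methylpent-2-en-1-yl]-4-methylidene-5-oxooxolan-3-yl]-3-iodobut-2-ene-1,4-diyl bis[(2R)-2-methylbutanoate] | C=C1C(=O)O[C@@H](C/C(C)=C/CCO[Si](C)(C)C(C)(C)C)[C@@H]1[C@@H](/C=C(I)\COC(=O)[C@H](C)CC)OC(=O)[C@H](C)CC | intermediate
21 | (1S,2E)-1-[(2S,3R)-2-[(2E)-5-hydroxy-2-methylpent-2-en-1-yl]-4-methylidene-5-oxooxolan-3-yl]-3-iodobut-2-ene-1,4-diyl bis[(2R)-2-methylbutanoate] | C=C1C(=O)O[C@@H](C/C(C)=C/CCO)[C@@H]1[C@@H](/C=C(I)\COC(=O)[C@H](C)CC)OC(=O)[C@H](C)CC | intermediate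
22 | (1S,2E)-3-iodo-1-[(2S,3R)-4-methylidene-2-[(2E)-2-methyl-5-oxopent-2-en-1-yl]-5-oxooxolan-3-yl]but-2-ene-1,4-diyl bis[(2R)-2-methylbutanoate] | C=C1C(=O)O[C@@H](C/C(C)=C/CC=O)[C@@H]1[C@@H](/C=C(I)\COC(=O)[C@H](C)CC)OC(=O)[C@H](C)CC | intermediate
23 | alkenylchromium dichloride from 22, trivalent chromium in place of iodine (not isolated) | C=C1C(=O)O[C@@H](C/C(C)=C/CC=O)[C@@H]1[C@@H](/C=C(\COC(=O)[C@H](C)CC)[Cr](Cl)Cl)OC(=O)[C@H](C)CC | intermediate
24 | (3R,6R,7R,8S)-3-hydroxy-6,15-bis[(2R)-2-methylbutanoyloxy]germacra-1(10)E,4E,11(13)-trien-12,8-olide (3α-hydroxy, 6α-acyloxy, 7α-H, 8β-H) | C=C1C(=O)O[C@H]2C/C(C)=C/C[C@@H](O)/C(COC(=O)[C@H](C)CC)=C/[C@@H](OC(=O)[C@H](C)CC)[C@H]12 | target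

**Step count.** Total: 13 steps. Longest linear sequence: 11 steps (steps 1–6 and 9–13, from pent-3-yn-1-ol).

**Steps most likely to fail**

1. Step 13. The facial selectivity of the addition to the C3 aldehyde may be poor, because the ring-closing conformation can override the ligand and deliver mainly the C3 epimer. Fallback, from 22 back to 24: the ring would be closed without the chiral ligand (CrCl2, catalytic NiCl2, DMSO, high dilution), accepting the 3S alcohol (3S,6R,7R,8S)-3-hydroxy-6,15-bis[(2R)-2-methylbutanoyloxy]germacra-1(10)E,4E,11(13)-trien-12,8-olide F1 alongside 24. The mixture would be oxidised with Dess–Martin periodinane to the C3 enone (6R,7R,8S)-6,15-bis[(2R)-2-methylbutanoyloxy]-3-oxogermacra-1(10)E,4E,11(13)-trien-12,8-olide F2. This would be reduced with (S)-Me-CBS oxazaborolidine and catecholborane in toluene at −78 °C, so that the C3 configuration is set by catalyst-controlled hydride delivery, returning to 24.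

2. Step 9. The lactol may lose water and aromatise to 3-iodofuran, or fail to open, so that the allylindium reagent is protonated instead of adding. Fallback, from 12 back to 20: the alkene geometry would be set after the coupling.
   - But-2-yne-1,4-diol (purchased, used in excess) would be mono-esterified with 19 (DCC, DMAP) to 4-hydroxybut-2-yn-1-yl (2R)-2-methylbutanoate F3.
   - Oxidation with MnO2 would give 4-oxobut-2-yn-1-yl (2R)-2-methylbutanoate F4.
   - Barbier allylation of F4 with 12 (zinc dust, THF/saturated aqueous NH4Cl), through the same chair transition state, would give the propargylic alcohol (4S)-4-hydroxy-4-[(2S,3S)-2-[(2E)-5-((tert-butyldimethylsilyl)oxy)-2-methylpent-2-en-1-yl]-4-methylidene-5-oxooxolan-3-yl]but-2-yn-1-yl (2R)-2-methylbutanoate F5.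
   - Steglich esterification with 19 would give the alkyne diester (1S)-1-[(2S,3R)-2-[(2E)-5-((tert-butyldimethylsilyl)oxy)-2-methylpent-2-en-1-yl]-4-methylidene-5-oxooxolan-3-yl]but-2-yne-1,4-diyl bis[(2R)-2-methylbutanoate] F6.
   - Syn hydrostannation with Bu3SnH and catalytic Pd(PPh3)4, tin going to the less hindered C4, would give the alkenylstannane (1S,2E)-1-[(2S,3R)-2-[(2E)-5-((tert-butyldimethylsilyl)oxy)-2-methylpent-2-en-1-yl]-4-methylidene-5-oxooxolan-3-yl]-3-(tributylstannyl)but-2-ene-1,4-diyl bis[(2R)-2-methylbutanoate] F7.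
   - Iododestannylation (iodine, CH2Cl2, 0 °C) with retention would return to 20.

3. Step 6. Metathesis at the 1,1-disubstituted acrylate may be slow and the allylic bromide may decompose the catalyst, so that oligomers form instead of the butenolide. Fallback, from 9 back to 12: the bromide would be introduced after ring closure.
   - Acylation of 9 with acryloyl chloride and Et3N would give (3S,5E)-8-[(tert-butyldimethylsilyl)oxy]-5-methylocta-1,5-dien-3-yl acrylate F8.
   - Ring-closing metathesis with second-generation Grubbs catalyst would give (5S)-5-[(2E)-5-((tert-butyldimethylsilyl)oxy)-2-methylpent-2-en-1-yl]furan-2(5H)-one F9.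
   - Morita–Baylis–Hillman hydroxymethylation (aqueous formaldehyde, imidazole, THF/H2O) would give (5S)-3-(hydroxymethyl)-5-[(2E)-5-((tert-butyldimethylsilyl)oxy)-2-methylpent-2-en-1-yl]furan-2(5H)-one F10.
   - Appel bromination (CBr4, PPh3) would return to 12.

Further compounds
F1 | step 13 | (3S,6R,7R,8S)-3-hydroxy-6,15-bis[(2R)-2-methylbutanoyloxy]germacra-1(10)E,4E,11(13)-trien-12,8-olide | C=C1C(=O)O[C@H]2C/C(C)=C/C[C@H](O)/C(COC(=O)[C@H](C)CC)=C/[C@@H](OC(=O)[C@H](C)CC)[C@H]12
F2 | step 13 | (6R,7R,8S)-6,15-bis[(2R)-2-methylbutanoyloxy]-3-oxogermacra-1(10)E,4E,11(13)-trien-12,8-olide | C=C1C(=O)O[C@H]2C/C(C)=C/CC(=O)/C(COC(=O)[C@H](C)CC)=C/[C@@H](OC(=O)[C@H](C)CC)[C@H]12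
F3 | step 9 | 4-hydroxybut-2-yn-1-yl (2R)-2-methylbutanoate | OCC#CCOC(=O)[C@H](C)CC
F4 | step 9 | 4-oxobut-2-yn-1-yl (2R)-2-methylbutanoate | O=CC#CCOC(=O)[C@H](C)CC
F5 | step 9 | (4S)-4-hydroxy-4-[(2S,3S)-2-[(2E)-5-((tert-butyldimethylsilyl)oxy)-2-methylpent-2-en-1-yl]-4-methylidene-5-oxooxolan-3-yl]but-2-yn-1-yl (2R)-2-methylbutanoate | C=C1C(=O)O[C@@H](C/C(C)=C/CCO[Si](C)(C)C(C)(C)C)[C@@H]1[C@H](O)C#CCOC(=O)[C@H](C)CC
F6 | step 9 | (1S)-1-[(2S,3R)-2-[(2E)-5-((tert-butyldimethylsilyl)oxy)-2-methylpent-2-en-1-yl]-4-methylidene-5-oxooxolan-3-yl]but-2-yne-1,4-diyl bis[(2R)-2-methylbutanoate] | C=C1C(=O)O[C@@H](C/C(C)=C/CCO[Si](C)(C)C(C)(C)C)[C@@H]1[C@@H](C#CCOC(=O)[C@H](C)CC)OC(=O)[C@H](C)CC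
F7 | step 9 | (1S,2E)-1-[(2S,3R)-2-[(2E)-5-((tert-butyldimethylsilyl)oxy)-2-methylpent-2-en-1-yl]-4-methylidene-5-oxooxolan-3-yl]-3-(tributylstannyl)but-2-ene-1,4-diyl bis[(2R)-2-methylbutanoate] | C=C1C(=O)O[C@@H](C/C(C)=C/CCO[Si](C)(C)C(C)(C)C)[C@@H]1[C@@H](/C=C(\COC(=O)[C@H](C)CC)[Sn](CCCC)(CCCC)CCCC)OC(=O)[C@H](C)CC
F8 | step 6 | (3S,5E)-8-[(tert-butyldimethylsilyl)oxy]-5-methylocta-1,5-dien-3-yl acrylate | C=CC(=O)O[C@H](C=C)C/C(C)=C/CCO[Si](C)(C)C(C)(C)C
F9 | step 6 | (5S)-5-[(2E)-5-((tert-butyldimethylsilyl)oxy)-2-methylpent-2-en-1-yl]furan-2(5H)-one | O=C1O[C@@H](C/C(C)=C/CCO[Si](C)(C)C(C)(C)C)C=C1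
F10 | step 6 | (5S)-3-(hydroxymethyl)-5-[(2E)-5-((tert-butyldimethylsilyl)oxy)-2-methylpent-2-en-1-yl]furan-2(5H)-one | O=C1O[C@@H](C/C(C)=C/CCO[Si](C)(C)C(C)(C)C)C=C1CO
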